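How much does the rate of making target in this flask rise, in percent, for one percent more free catalyst or one percent more coupling partner, at 10% conversion of the starting material?

| flask | starting material | second substrate | coupling partner | free catalyst | remark |
|---|---|---|---|---|---|
| south | 0.77 M | 1.1 M | 1.39 M | 24 mM | run made earlier |
| north-east | 0.77 M | 1.7 M | 1.39 M | 24 mM | run made earlier |
| south-east | 0.77 M | 0.77 M | 1.39 M | 36 mM | run made earlier |
| flask | 0.77 M | 0.770 M | 1.39 M | 24 mM |  |

| south: time / h | south: target / % | north-east: time / h | north-east: target / % | south-east: time / h | south-east: target / % |
|---|---|---|---|---|---|
| 4.00 | 90.8 | 2.50 | 69.1 | 2.50 | 89.2 |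
| 10.0 | 100.3 | 6.00 | 98.7 | 6.00 | 99.3 |
| 20.0 | 99.8 | 12.0 | 100.0 | 12.0 | 99.5 |
| 30.0 | 99.4 | 30.0 | 98.9 | 30.0 | 100.5 |

(standard deviation of a reading: 0.5 percentage points)

- apparent order in free catalyst when 10% of the starting material are converted (percent change of the rate of making target for one percent more free catalyst charged)
- apparent order in coupling partner when 10% of the starting material are converted (percent change of the rate of making target for one percent more coupling partner charged)

- on the list of suspects stand: starting material + free catalyst <-> catalyst intermediate A; coupling partner + catalyst intermediate A -> free catalyst + target; second substrate + free catalyst <-> catalyst intermediate B; coupling partner + catalyst intermediate B -> free catalyst + second product; 2 second substrate -> self-condensation product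
- what is bound to the catalyst counts as converted
- no earlier run changes the charge of coupling partner; that part of a forecast is a guess

The bench rule says order 1 in each. For free catalyst, its border is the ratio of catalyst to starting material, 3.12%, and catalyst this dilute cannot bind away much substrate. The runs agree: the south-east run has 0.938 of the south run's catalyst-time and 0.933 of its first-order progress, although their second substrate differs. I take order 1.

For coupling partner, the rule holds when the catalyst waits on intermediate A, the resting state. Let θ be the share waiting there; in a two-step cycle, the order in starting material is 1 − θ, and the order in coupling partner is θ if the binding does not run back and above θ if it does.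

In the north-east run, the first-order constant of starting material rises from 0.470 h⁻¹ to 0.905 h⁻¹, while the geometric middle of what is left falls from 55.6% to 6.34%. That gives θ = 0.302 on a first round. Coupling partner also falls, from 75.4% to 48.1% of its charge, and putting that back, with its order taken as θ, gives θ = 0.381. This is rough, since the last reading leaves 1.30% with a scatter of 0.5 percentage points.

With θ = a/(a + h), where a is the fraction left, h is the fraction left at which half the catalyst waits: h = 0.305. At 10% conversion I reckon θ = 0.747, and I take that as my low mark for the order in coupling partner.

The forecast gives 1 (0.9 to 1.03) and 0.8 (0.45 to 1.05), against my 1 and my low mark of 0.747: “No run varies the coupling partner, so I guess about 0.8, with a wide range.”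

The simulation gives 1.0 in free catalyst and 0.91 in coupling partner, which is 0.163 above my low mark.

    starting material + free catalyst ⇌ catalyst intermediate A (K = 21.0 M⁻¹, k = 0.0430 M⁻¹ s⁻¹)
    coupling partner + catalyst intermediate A → free catalyst + target (k = 0.00340 M⁻¹ s⁻¹)
    second substrate + free catalyst ⇌ catalyst intermediate B (K = 0.710 M⁻¹, k = 0.00110 M⁻¹ s⁻¹)
    coupling partner + catalyst intermediate B → free catalyst + second product (k = 5.00 × 10⁻⁴ M⁻¹ s⁻¹)
    2 second substrate → self-condensation product (k = 3.40 × 10⁻⁵ M⁻¹ s⁻¹)

At the start, the forward step to intermediate A uses free catalyst 39 times as fast as the forward step to intermediate B. In this flask at 2.50 h, with 25.9% of the starting material left, h gives a share of 45.9%, and intermediate A holds 58.3% of the catalyst.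

The numbers in the tables were computed with constants of no real substance, and the scatter is random.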